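**Plan**

- Retrosynthesis: the C-acetyl bond on ring B and the one silyl ether are cut first. Ring B is a cyclohexane-1,3,5-trione whose quaternary carbon (methyl, geranyl) lies between two carbonyls, with the bridge CH2 on the ring carbon beyond one of them. It is opened between that bridge-bearing carbon and the carbonyl carbon next to the quaternary centre, which maps it onto a methyl 2,2-disubstituted 3,5-dioxoheptanoate already carrying ring A on C7.
- The C4–C5 bond of this chain is cut next (Claisen) into a chiral methyl ketone and a chromene-fused dihydrocoumarin. The lactone goes back to phloroglucinol, butanoyl chloride, acrylic acid and 3-methylbut-2-enal.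
- Forward: ring A is acylated, alkylated and silylated at the para oxygen; the pyran ring is annulated; the lactone ring is closed; the chain is joined by opening the lactone; ring B is closed by Dieckmann condensation; C-acetylation and desilylation finish the target.
- Stereochemistry: the only stereocentre, the quaternary carbon of ring B, comes from a double Fráter–Seebach alkylation of methyl (S)-3-hydroxybutanoate (methyl first, geranyl second), after which the controlling carbinol is oxidised. The E alkene comes with geranyl bromide.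

Key step: step 11

Remark: ring B is written throughout in the enol tautomer of the target SMILES. The tautomers interconvert without touching the quaternary carbon, and the descriptors for ring B compounds refer to that drawing. S in 20 and R in 22 and 23 are the same spatial arrangement; the acetyl group only exchanges the CIP priorities of the two flanking ring carbons.

Remark: in 19 the heptanoate chain is numbered C1 (ester), C2 (quaternary), C3 and C5 (ketones), C7 (benzylic CH2 on ring A).

**Step 1**
Reactants: 1 methyl (3S)-3-hydroxybutanoate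
Product: 2 methyl (2S,3S)-3-hydroxy-2-methylbutanoate
Conditions: LiN(iPr)2 (2.2 equiv), THF, −78 to −20 °C; MeI, DMPU, −78 to 0 °C
Reagents that add atoms: iodomethane, CI
Why: Fráter–Seebach alkylation: the lithium-chelated alkoxide–enolate dianion is methylated on the face opposite the carbinol methyl group, which should give mainly the anti (2S,3S) ester (C2 is planarised again in step 2, so its purity is not critical).

**Step 2**
Reactants: 2 methyl (2S,3S)-3-hydroxy-2-methylbutanoate; 3 geranyl bromide, (2E)-1-bromo-3,7-dimethylocta-2,6-diene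
Product: 4 methyl (2S,4E)-2-[(1S)-1-hydroxyethyl]-2,5,9-trimethyldeca-4,8-dienoate
Conditions: LiN(iPr)2 (2.2 equiv), THF, −78 to −20 °C; 3, DMPU, −78 to 0 °C
Reagents that add atoms: none
Why: Second Fráter–Seebach alkylation: deprotonation gives a tetrasubstituted enolate whose geometry is fixed by the six-membered lithium chelate, and the allylic bromide again enters anti to the carbinol methyl group (SN2 at the primary carbon, E alkene kept), so the order methyl-then-geranyl sets the quaternary carbon as 2S under control of the (S)-carbinol.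

**Step 3**
Reactants: 4 methyl (2S,4E)-2-[(1S)-1-hydroxyethyl]-2,5,9-trimethyldeca-4,8-dienoate
Product: 5 methyl (2S,4E)-2-acetyl-2,5,9-trimethyldeca-4,8-dienoate
Conditions: Dess–Martin periodinane, pyridine, CH2Cl2, 0 °C to rt
Reagents that add atoms: none
Why: Dess–Martin oxidation of the secondary alcohol gives the β-keto ester; the quaternary α-carbon has no hydrogen and cannot epimerise, and the carbinol stereocentre that controlled step 2 is erased on purpose.

**Step 4**
Reactants: 6 phloroglucinol (benzene-1,3,5-triol); 7 butanoyl chloride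
Product: 8 1-(2,4,6-trihydroxyphenyl)butan-1-one
Conditions: AlCl3 (3.5 equiv), PhNO2, 0 to 60 °C; then aq. HCl
Reagents that add atoms: none
Why: Friedel–Crafts acylation of the threefold-symmetric triol, in which all ring positions are equivalent and the first acyl group deactivates the ring against a second acylation.

**Step 5**
Reactants: 8 1-(2,4,6-trihydroxyphenyl)butan-1-one; 9 acrylic acid (prop-2-enoic acid)
Product: 12 methyl 3-(3-butanoyl-2,4,6-trihydroxyphenyl)propanoate, via 6-butanoyl-5,7-dihydroxychroman-2-one 10 (not isolated), via 8-butanoyl-5,7-dihydroxychroman-2-one 11 (not isolated)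
Conditions: 9 (1.1 equiv), MeSO3H, 60 °C; then MeOH, 60 °C; cold NaHCO3 work-up
Reagents that add atoms: methanol, CO
Why: Acid-mediated Friedel–Crafts conjugate addition (hydroarylation) of acrylic acid at one of the two equivalent free ring carbons closes a dihydrocoumarin onto either flanking hydroxyl, and acid-catalysed methanolysis (Fischer-type transesterification) of both lactones converges on one open-chain methyl ester, so the lactone regiochemistry does not matter.

**Step 6**
Reactants: 12 methyl 3-(3-butanoyl-2,4,6-trihydroxyphenyl)propanoate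
Product: 13 methyl 3-[3-butanoyl-2,4-dihydroxy-6-(triisopropylsilyloxy)phenyl]propanoate
Conditions: iPr3SiCl (1.05 equiv), imidazole, DMF, 0 °C
Reagents that add atoms: chlorotriisopropylsilane, CC(C)[Si](Cl)(C(C)C)C(C)C
Why: Selective phenol silylation: the hydroxyl para to the butanoyl group is the most acidic and the only one that cannot hydrogen-bond to the ketone, so one equivalent of the bulky chlorosilane should take it first, which blocks the oxygen that must stay out of the pyran ring.

**Step 7**
Reactants: 13 methyl 3-[3-butanoyl-2,4-dihydroxy-6-(triisopropylsilyloxy)phenyl]propanoate; 14 3-methylbut-2-enal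
Product: 16 methyl 3-[8-butanoyl-7-hydroxy-2,2-dimethyl-5-(triisopropylsilyloxy)-2H-chromen-6-yl]propanoate, via ortho-quinone methide 15 (not isolated)
Conditions: 14 (2 equiv), ethylenediammonium diacetate (20 mol %), toluene, 110 °C
Reagents that add atoms: none
Why: Amine-catalysed chromene annulation (Knoevenagel-type condensation at the only free ring carbon, then oxa-6π electrocyclisation of the ortho-quinone methide): with the para oxygen silylated the ring can close only onto the hydroxyl beside the butanoyl group, which fixes the 8-acyl chromene regiochemistry.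

**Step 8**
Reactants: 16 methyl 3-[8-butanoyl-7-hydroxy-2,2-dimethyl-5-(triisopropylsilyloxy)-2H-chromen-6-yl]propanoate
Product: 17 3-[8-butanoyl-7-hydroxy-2,2-dimethyl-5-(triisopropylsilyloxy)-2H-chromen-6-yl]propanoic acid
Conditions: Me3SnOH, 1,2-dichloroethane, 80 °C; dilute aq. HCl wash
Reagents that add atoms: trimethyltin hydroxide, C[Sn](C)(C)O
Why: Ester hydrolysis with trimethyltin hydroxide under near-neutral conditions, chosen because it spares the aryl silyl ether and the chromene.

**Step 9**
Reactants: 17 3-[8-butanoyl-7-hydroxy-2,2-dimethyl-5-(triisopropylsilyloxy)-2H-chromen-6-yl]propanoic acid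
Product: 18 10-butanoyl-8,8-dimethyl-5-(triisopropylsilyloxy)-3,4-dihydro-2H,8H-pyrano[3,2-g]chromen-2-one
Conditions: N-(3-dimethylaminopropyl)-N′-ethylcarbodiimide hydrochloride, DMAP, CH2Cl2 (high dilution), 0 °C to rt
Reagents that add atoms: none
Why: Carbodiimide (Steglich-type) lactonisation: irreversible activation of the acid lets the hydrogen-bonded phenol close the six-membered aryl lactone, which is the activated, alkoxide-free acyl donor for the next step.

**Step 10**
Reactants: 5 methyl (2S,4E)-2-acetyl-2,5,9-trimethyldeca-4,8-dienoate; 18 10-butanoyl-8,8-dimethyl-5-(triisopropylsilyloxy)-3,4-dihydro-2H,8H-pyrano[3,2-g]chromen-2-one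
Product: 19 methyl (2S)-7-[8-butanoyl-7-hydroxy-2,2-dimethyl-5-(triisopropylsilyloxy)-2H-chromen-6-yl]-2-[(2E)-3,7-dimethylocta-2,6-dien-1-yl]-2-methyl-3,5-dioxoheptanoate
Conditions: 5 (2.1 equiv), LiN(iPr)2 (2.05 equiv), THF, −78 °C; then 18 (1 equiv), −78 to −40 °C; aq. NH4Cl
Reagents that add atoms: none
Why: Crossed Claisen condensation: the kinetic lithium enolate of the methyl ketone (its only enolisable position) adds to the aryl ester carbonyl and the ring opens with phenoxide as leaving group, so no alkoxide is set free that could cleave the non-enolisable β-keto ester unit, the liberated ortho-phenoxide deactivates the butanoyl group, and the second equivalent of enolate takes up the acidic diketone proton (the excess ketone is to be recovered).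

**Step 11**
Reactants: 19 methyl (2S)-7-[8-butanoyl-7-hydroxy-2,2-dimethyl-5-(triisopropylsilyloxy)-2H-chromen-6-yl]-2-[(2E)-3,7-dimethylocta-2,6-dien-1-yl]-2-methyl-3,5-dioxoheptanoate
Product: 20 (4S)-6-{[8-butanoyl-7-hydroxy-2,2-dimethyl-5-(triisopropylsilyloxy)-2H-chromen-6-yl]methyl}-4-[(2E)-3,7-dimethylocta-2,6-dien-1-yl]-3,5-dihydroxy-4-methylcyclohexa-2,5-dien-1-one
Conditions: LiN(iPr)2 (4.5 equiv), THF, −78 to 0 °C; then aq. HCl (1 M), 0 °C
Reagents that add atoms: none
Why: Excess LiN(iPr)2 removes the phenol proton, the C4 proton between the two ketones and then the only remaining γ-proton, at C6 (the carbon that carries the bridge CH2; C2 is quaternary), so the terminal carbanion of the 1,3-diketone dianion is the most nucleophilic site; it adds to the ester carbonyl C1 and methoxide leaves. This is an intramolecular Claisen (Dieckmann) condensation of the kind known for dianions of 3,5-dioxo esters on the way to cyclohexane-1,3,5-triones. Ring B closes in a 6-exo-trig mode through the C6–C1 bond, and the trione is at once deprotonated to its stabilised enolate, which makes the closure irreversible. No new stereocentre forms; the quaternary carbon from step 2 has no α-hydrogen and is carried through, and because the base is an amide at low temperature and the C3 carbonyl is masked as an enolate, the methoxide set free should not start a retro-Claisen cleavage to an achiral malonate-type fragment. The step needs C- over O-acylation and attack through C6 only: the dianion puts the reactive charge on C6, attack through C4 would give a four-membered ring, and the butanoyl group beside the phenoxide is a poor electrophile and, if enolised by the excess base, a spectator too far from the ester to close a ring.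

**Step 12**
Reactants: 20 (4S)-6-{[8-butanoyl-7-hydroxy-2,2-dimethyl-5-(triisopropylsilyloxy)-2H-chromen-6-yl]methyl}-4-[(2E)-3,7-dimethylocta-2,6-dien-1-yl]-3,5-dihydroxy-4-methylcyclohexa-2,5-dien-1-one
Product: 22 (4R)-2-acetyl-6-{[8-butanoyl-7-hydroxy-2,2-dimethyl-5-(triisopropylsilyloxy)-2H-chromen-6-yl]methyl}-4-[(2E)-3,7-dimethylocta-2,6-dien-1-yl]-3,5-dihydroxy-4-methylcyclohexa-2,5-dien-1-one, via ring B enol acetate 21 (not isolated)
Conditions: Ac2O (1.1 equiv), Et3N, DMAP, CH2Cl2, 0 °C to rt
Reagents that add atoms: acetic anhydride, CC(=O)OC(C)=O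
Why: C-acylation of a cyclic 1,3-dicarbonyl by O-acetylation and DMAP-mediated O-to-C acyl shift (Steglich-type rearrangement, as used for 2-acylcyclohexane-1,3-diones): the acidic trione reacts ahead of the hydrogen-bonded, doubly flanked phenol, and only the free ring B methine can give the stable enolised 2-acyl trione, so reversible acyl transfer should funnel the acetyl group there.

**Step 13**
Reactants: 22 (4R)-2-acetyl-6-{[8-butanoyl-7-hydroxy-2,2-dimethyl-5-(triisopropylsilyloxy)-2H-chromen-6-yl]methyl}-4-[(2E)-3,7-dimethylocta-2,6-dien-1-yl]-3,5-dihydroxy-4-methylcyclohexa-2,5-dien-1-one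
Product: 23 (4R)-2-acetyl-6-[(8-butanoyl-5,7-dihydroxy-2,2-dimethyl-2H-chromen-6-yl)methyl]-4-[(2E)-3,7-dimethylocta-2,6-dien-1-yl]-3,5-dihydroxy-4-methylcyclohexa-2,5-dien-1-one (CNP0152509.1)
Conditions: Bu4NF, AcOH, THF, 0 °C
Reagents that add atoms: none
Why: Fluoride cleavage of the aryl silyl ether (silyl ether deprotection), buffered with acetic acid so that the acidic polyphenol is not exposed to basic fluoride; no stereocentre is touched.

**Compound list**

1 | methyl (3S)-3-hydroxybutanoate | C[C@H](O)CC(=O)OC | starting material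
2 | methyl (2S,3S)-3-hydroxy-2-methylbutanoate | C[C@H](O)[C@H](C)C(=O)OC | intermediate
3 | geranyl bromide, (2E)-1-bromo-3,7-dimethylocta-2,6-diene | BrC/C=C(\C)CCC=C(C)C | starting material
4 | methyl (2S,4E)-2-[(1S)-1-hydroxyethyl]-2,5,9-trimethyldeca-4,8-dienoate | C[C@H](O)[C@](C)(C/C=C(\C)CCC=C(C)C)C(=O)OC | intermediate
5 | methyl (2S,4E)-2-acetyl-2,5,9-trimethyldeca-4,8-dienoate | CC(=O)[C@](C)(C/C=C(\C)CCC=C(C)C)C(=O)OC | intermediate
6 | phloroglucinol (benzene-1,3,5-triol) | Oc1cc(O)cc(O)c1 | starting material
7 | butanoyl chloride | CCCC(Cl)=O | starting material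
8 | 1-(2,4,6-trihydroxyphenyl)butan-1-one | CCCC(=O)c1c(O)cc(O)cc1O | intermediate
9 | acrylic acid (prop-2-enoic acid) | C=CC(=O)O | starting material
10 | 6-butanoyl-5,7-dihydroxychroman-2-one (lactone through the oxygen para to the butanoyl group) | O=C1CCc2c(O)c(C(=O)CCC)c(O)cc2O1 | intermediate
11 | 8-butanoyl-5,7-dihydroxychroman-2-one (lactone through an oxygen ortho to the butanoyl group) | O=C1CCc2c(O)cc(O)c(C(=O)CCC)c2O1 | intermediate
12 | methyl 3-(3-butanoyl-2,4,6-trihydroxyphenyl)propanoate | CCCC(=O)c1c(O)cc(O)c(CCC(=O)OC)c1O | intermediate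
13 | methyl 3-[3-butanoyl-2,4-dihydroxy-6-(triisopropylsilyloxy)phenyl]propanoate | CCCC(=O)c1c(O)cc(O[Si](C(C)C)(C(C)C)C(C)C)c(CCC(=O)OC)c1O | intermediate
14 | 3-methylbut-2-enal | CC(C)=CC=O | starting material
15 | ortho-quinone methide from 13 and 14 by loss of water (exocyclic C=CH–CH=CMe2 on the former free ring carbon, C=O at the former hydroxyl beside the butanoyl group) | CCCC(=O)C1=C(O)C(CCC(=O)OC)=C(O[Si](C(C)C)(C(C)C)C(C)C)C(=CC=C(C)C)C1=O | intermediate
16 | methyl 3-[8-butanoyl-7-hydroxy-2,2-dimethyl-5-(triisopropylsilyloxy)-2H-chromen-6-yl]propanoate | CCCC(=O)c1c(O)c(CCC(=O)OC)c(O[Si](C(C)C)(C(C)C)C(C)C)c2c1OC(C)(C)C=C2 | intermediate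
17 | 3-[8-butanoyl-7-hydroxy-2,2-dimethyl-5-(triisopropylsilyloxy)-2H-chromen-6-yl]propanoic acid | CCCC(=O)c1c(O)c(CCC(=O)O)c(O[Si](C(C)C)(C(C)C)C(C)C)c2c1OC(C)(C)C=C2 | intermediate
18 | 10-butanoyl-8,8-dimethyl-5-(triisopropylsilyloxy)-3,4-dihydro-2H,8H-pyrano[3,2-g]chromen-2-one | CCCC(=O)c1c2OC(=O)CCc2c(O[Si](C(C)C)(C(C)C)C(C)C)c2c1OC(C)(C)C=C2 | intermediate
19 | methyl (2S)-7-[8-butanoyl-7-hydroxy-2,2-dimethyl-5-(triisopropylsilyloxy)-2H-chromen-6-yl]-2-[(2E)-3,7-dimethylocta-2,6-dien-1-yl]-2-methyl-3,5-dioxoheptanoate | CCCC(=O)c1c(O)c(CCC(=O)CC(=O)[C@](C)(C/C=C(\C)CCC=C(C)C)C(=O)OC)c(O[Si](C(C)C)(C(C)C)C(C)C)c2c1OC(C)(C)C=C2 | intermediate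
20 | (4S)-6-{[8-butanoyl-7-hydroxy-2,2-dimethyl-5-(triisopropylsilyloxy)-2H-chromen-6-yl]methyl}-4-[(2E)-3,7-dimethylocta-2,6-dien-1-yl]-3,5-dihydroxy-4-methylcyclohexa-2,5-dien-1-one | CCCC(=O)c1c(O)c(CC2=C(O)[C@@](C)(C/C=C(\C)CCC=C(C)C)C(O)=CC2=O)c(O[Si](C(C)C)(C(C)C)C(C)C)c2c1OC(C)(C)C=C2 | intermediate
21 | enol acetate of 20 (acetoxy group on the ring B enol oxygen between the quaternary carbon and the free methine; configuration as in 20) | CCCC(=O)c1c(O)c(CC2=C(O)[C@@](C)(C/C=C(\C)CCC=C(C)C)C(OC(C)=O)=CC2=O)c(O[Si](C(C)C)(C(C)C)C(C)C)c2c1OC(C)(C)C=C2 | intermediate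
22 | (4R)-2-acetyl-6-{[8-butanoyl-7-hydroxy-2,2-dimethyl-5-(triisopropylsilyloxy)-2H-chromen-6-yl]methyl}-4-[(2E)-3,7-dimethylocta-2,6-dien-1-yl]-3,5-dihydroxy-4-methylcyclohexa-2,5-dien-1-one | CCCC(=O)c1c(O)c(CC2=C(O)[C@@](C)(C/C=C(\C)CCC=C(C)C)C(O)=C(C(C)=O)C2=O)c(O[Si](C(C)C)(C(C)C)C(C)C)c2c1OC(C)(C)C=C2 | intermediate
23 | (4R)-2-acetyl-6-[(8-butanoyl-5,7-dihydroxy-2,2-dimethyl-2H-chromen-6-yl)methyl]-4-[(2E)-3,7-dimethylocta-2,6-dien-1-yl]-3,5-dihydroxy-4-methylcyclohexa-2,5-dien-1-one | CCCC(=O)c1c(O)c(CC2=C(O)[C@@](C)(C/C=C(\C)CCC=C(C)C)C(O)=C(C(C)=O)C2=O)c(O)c2c1OC(C)(C)C=C2 | target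

**Totals**

Total step count: 13.
Longest linear sequence: 10 steps (steps 4 to 13, from phloroglucinol). The chiral branch (steps 1 to 3) joins at step 10.

**Steps most likely to fail**

Step 11 (key step). The lithium phenoxide–dienolate polyanion may aggregate, so that the terminal carbanion forms incompletely and the ester is attacked through oxygen or not at all. The fallback sets out from 19 and caps the phenol first. Treatment with tert-butyldimethylsilyl triflate and 2,6-lutidine, followed by a short wash with dilute aqueous acid to cleave the enol silyl ether of the diketone that forms alongside, should give the bis-silyl diketo ester F1. With the phenoxide gone, LiN(iPr)2 (3.5 equiv) should form the butanoyl enolate and the diketone dianion and close ring B to the bis-silyl trione F2. This is C-acetylated as in step 12 to the bis-silyl acetyl trione F3, and Bu4NF/AcOH then removes both silyl groups, so the sequence comes back to the route at 23.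

Step 7. Condensation at the ring carbon beside the bulky silyloxy group may be slow, with silyl transfer between phenols or polymerisation of the enal taking over. The fallback sets out from 13 and builds the pyran ring by the propargyl ether route. O-Alkylation of the less hindered free hydroxyl (the one between the butanoyl group and the ring hydrogen) with 3-chloro-3-methylbut-1-yne, DBU and catalytic CuCl2 in MeCN should give the aryl 1,1-dimethylpropargyl ether F4. Heating in xylene at 140 °C should then bring about aromatic Claisen rearrangement to the only free ortho carbon, 1,5-hydrogen shift and oxa-6π closure, which comes back to the route at 16.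

Step 5. Acid-promoted loss of the butanoyl group or a second alkylation at the remaining ring carbon may erode the material. The fallback sets out from 6 and inverts the order of substitution. Phloroglucinol 6 and acrylic acid 9 are condensed over a sulfonic acid ion-exchange resin in toluene to the known 5,7-dihydroxychroman-2-one F5. Friedel–Crafts butanoylation with 7 and AlCl3 then gives the lactones 10 and 11, and methanolysis of the crude mixture as in step 5 comes back to the route at 12.

**Further compounds**

F1 | step 11 | methyl (2S)-7-[8-butanoyl-7-(tert-butyldimethylsilyloxy)-2,2-dimethyl-5-(triisopropylsilyloxy)-2H-chromen-6-yl]-2-[(2E)-3,7-dimethylocta-2,6-dien-1-yl]-2-methyl-3,5-dioxoheptanoate | CCCC(=O)c1c(O[Si](C)(C)C(C)(C)C)c(CCC(=O)CC(=O)[C@](C)(C/C=C(\C)CCC=C(C)C)C(=O)OC)c(O[Si](C(C)C)(C(C)C)C(C)C)c2c1OC(C)(C)C=C2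
F2 | step 11 | (4S)-6-{[8-butanoyl-7-(tert-butyldimethylsilyloxy)-2,2-dimethyl-5-(triisopropylsilyloxy)-2H-chromen-6-yl]methyl}-4-[(2E)-3,7-dimethylocta-2,6-dien-1-yl]-3,5-dihydroxy-4-methylcyclohexa-2,5-dien-1-one | CCCC(=O)c1c(O[Si](C)(C)C(C)(C)C)c(CC2=C(O)[C@@](C)(C/C=C(\C)CCC=C(C)C)C(O)=CC2=O)c(O[Si](C(C)C)(C(C)C)C(C)C)c2c1OC(C)(C)C=C2
F3 | step 11 | (4R)-2-acetyl-6-{[8-butanoyl-7-(tert-butyldimethylsilyloxy)-2,2-dimethyl-5-(triisopropylsilyloxy)-2H-chromen-6-yl]methyl}-4-[(2E)-3,7-dimethylocta-2,6-dien-1-yl]-3,5-dihydroxy-4-methylcyclohexa-2,5-dien-1-one | CCCC(=O)c1c(O[Si](C)(C)C(C)(C)C)c(CC2=C(O)[C@@](C)(C/C=C(\C)CCC=C(C)C)C(O)=C(C(C)=O)C2=O)c(O[Si](C(C)C)(C(C)C)C(C)C)c2c1OC(C)(C)C=C2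
F4 | step 7 | methyl 3-[3-butanoyl-2-hydroxy-4-(2-methylbut-3-yn-2-yloxy)-6-(triisopropylsilyloxy)phenyl]propanoate | CCCC(=O)c1c(OC(C)(C)C#C)cc(O[Si](C(C)C)(C(C)C)C(C)C)c(CCC(=O)OC)c1O
F5 | step 5 | 5,7-dihydroxychroman-2-one | O=C1CCc2c(O)cc(O)cc2O1
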